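**Strategy.** Everything rests on opening the six-membered lactone ring at its carbonyl (chroman-2-one numbering): C2 joins O1, which sits on C8a, to C3, and is excised as carbon monoxide. This exposes a phenol beside a C4=C3 1,1-diarylethene whose aryl groups are unlike, the central arene being forced out of plane by its C5 methyl and C8a hydroxyl. One Pd–H mediated operation should put H on C4, forge C3–C2 and O1–C2, close the lactone ring and set the only stereocentre. The precursor is the free resorcinol bearing the finished 4-methoxy-2-pyranone at C6 and a TIPS-protected 4-hydroxyphenyl group on the alkene, built from dibrominated orcinol bis(MOM) ether.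

Key step: step 11

Assumption: the sense of induction of the bisphosphine WingPhos (4,4'-di(anthracen-9-yl)-3,3'-di-tert-butyl-2,2',3,3'-tetrahydro-2,2'-bibenzo[d][1,3]oxaphosphole) cannot be assigned in advance; the (2S,2'S,3S,3'S) ligand is written, and its mirror image is to be used if a first run delivers the (4S) lactone. Anhydrous orcinol is used.

**Route**

Step 1
Reactants: 1 orcinol (5-methylbenzene-1,3-diol)
Product: 2 1,3-bis(methoxymethoxy)-5-methylbenzene
Conditions: MOMCl (2.5 equiv), i-Pr2NEt, CH2Cl2, 0 °C to rt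
Reagents that add atoms: chloromethyl methyl ether, COCCl
Why: Base-mediated O-alkylation of both phenols by the α-chloro ether (Williamson etherification) should give the bis-acetal, which withstands organolithium, enolate and cross-coupling conditions and later chelates lithium.

Step 2
Reactants: 2 1,3-bis(methoxymethoxy)-5-methylbenzene
Product: 3 2,4-dibromo-1,5-bis(methoxymethoxy)-3-methylbenzene
Conditions: NBS (2.05 equiv), MeCN, 0 °C to rt
Reagents that add atoms: N-bromosuccinimide, O=C1CCC(=O)N1Br
Why: Electrophilic aromatic bromination should occur twice para to an acetal oxygen, that is at the two equivalent positions flanking the methyl group, because the remaining position lies between both OMOM groups and is the most shielded.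

Step 3
Reactants: 3 2,4-dibromo-1,5-bis(methoxymethoxy)-3-methylbenzene, 4 carbon dioxide
Product: 6 3-bromo-4,6-bis(methoxymethoxy)-2-methylbenzoic acid, via aryllithium 5 (not isolated)
Conditions: n-BuLi (1.05 equiv), THF, −78 °C; CO2 (gas), −78 °C to rt; cold 1 M HCl to pH 3
Reagents that add atoms: none
Why: Bromine–lithium exchange at −78 °C outruns any deprotonation and stops after one exchange (the OMOM-chelated monoanion resists a second one), the aryllithium is carboxylated by CO2, and the mirror symmetry of the dibromide makes the regiochemistry unambiguous.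

Step 4
Reactants: 6 3-bromo-4,6-bis(methoxymethoxy)-2-methylbenzoic acid, 7 2,2,6-trimethyl-4H-1,3-dioxin-4-one
Product: 10 6-{2-[3-bromo-4,6-bis(methoxymethoxy)-2-methylphenyl]-2-oxoethyl}-2,2-dimethyl-4H-1,3-dioxin-4-one, via acyl imidazole 8 (not isolated), via lithium dienolate 9 (not isolated)
Conditions: 6, CDI, THF, rt; cannulated into 7 (3.5 equiv) + LiN(SiMe3)2 (3.5 equiv), THF, −78 to −20 °C; aq. NH4Cl
Reagents that add atoms: none
Why: Claisen-type C-acylation of the extended lithium enolate at its γ-carbon by the acyl imidazole should give the β-keto dioxinone; imidazolide activation avoids HCl and an acid chloride that the ortho OMOM group could attack, and the excess dienolate absorbs the imidazole N–H and the acidic product.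

Step 5
Reactants: 10 6-{2-[3-bromo-4,6-bis(methoxymethoxy)-2-methylphenyl]-2-oxoethyl}-2,2-dimethyl-4H-1,3-dioxin-4-one
Product: 13 6-[3-bromo-4,6-bis(methoxymethoxy)-2-methylphenyl]-4-methoxy-2H-pyran-2-one, via acylketene 11 (not isolated), via hydroxypyranone 12 (not isolated)
Conditions: PhMe, 110 °C; then K2CO3, Me2SO4, acetone, 56 °C
Reagents that add atoms: dimethyl sulfate, COS(=O)(=O)OC
Why: Thermal retro-hetero-Diels–Alder loss of acetone gives the acylketene, the enol oxygen of the aryl ketone adds to the ketene carbon to close the 4-hydroxy-2-pyranone, and the hard electrophile Me2SO4 then O-methylates the vinylogous acid at O4.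

Step 6
Reactants: 14 4'-hydroxyacetophenone
Product: 15 1-[4-(triisopropylsilyloxy)phenyl]ethanone
Conditions: TIPSCl, imidazole, DMF, rt
Reagents that add atoms: chlorotriisopropylsilane, CC(C)[Si](Cl)(C(C)C)C(C)C
Why: Imidazole-promoted silylation of the phenol gives a bulky aryl silyl ether that should survive n-BuLi at low temperature, aqueous phosphate, silyl triflate and catalytic sulfonic acid, and leaves with fluoride at the end.

Step 7
Reactants: 15 1-[4-(triisopropylsilyloxy)phenyl]ethanone
Product: 16 (E)-2,4,6-triisopropyl-N'-{1-[4-(triisopropylsilyloxy)phenyl]ethylidene}benzenesulfonohydrazide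
Conditions: 2,4,6-(i-Pr)3C6H2SO2NHNH2, MeOH, cat. AcOH, rt
Reagents that add atoms: 2,4,6-triisopropylbenzenesulfonyl hydrazide, CC(C)c1cc(C(C)C)c(S(=O)(=O)NN)c(C(C)C)c1
Why: Condensation of the ketone with the sulfonyl hydrazide should give the E-hydrazone, with the sulfonamide nitrogen syn to the methyl group as the Shapiro reaction requires, under acidity too weak to touch the silyl ether.

Step 8
Reactants: 16 (E)-2,4,6-triisopropyl-N'-{1-[4-(triisopropylsilyloxy)phenyl]ethylidene}benzenesulfonohydrazide
Product: 18 triisopropyl{4-[1-(4,4,5,5-tetramethyl-1,3,2-dioxaborolan-2-yl)vinyl]phenoxy}silane, via vinyllithium 17 (not isolated)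
Conditions: n-BuLi (2.2 equiv), THF, −78 to 0 °C; i-PrOBpin, −78 °C to rt; aq. NH4Cl
Reagents that add atoms: 2-isopropoxy-4,4,5,5-tetramethyl-1,3,2-dioxaborolane, CC(C)OB1OC(C)(C)C(C)(C)O1
Why: Shapiro reaction: double deprotonation (N–H, then the syn methyl group) and loss of sulfinate and N2 on warming give the 1-arylvinyllithium, which is trapped at boron by the isopropoxy boronate, so an ionisation-prone electron-rich 1-arylvinyl triflate is avoided.

Step 9
Reactants: 13 6-[3-bromo-4,6-bis(methoxymethoxy)-2-methylphenyl]-4-methoxy-2H-pyran-2-one, 18 triisopropyl{4-[1-(4,4,5,5-tetramethyl-1,3,2-dioxaborolan-2-yl)vinyl]phenoxy}silane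
Product: 19 6-[4,6-bis(methoxymethoxy)-2-methyl-3-{1-[4-(triisopropylsilyloxy)phenyl]vinyl}phenyl]-4-methoxy-2H-pyran-2-one
Conditions: Pd(OAc)2 (5 mol%), SPhos (10 mol%), K3PO4, PhMe/H2O, 90 °C
Reagents that add atoms: none
Why: Suzuki–Miyaura coupling, in which the bulky electron-rich SPhos ligand is suited to oxidative addition and reductive elimination at a doubly ortho-substituted aryl bromide, the vinyl boronate transmetalates readily, and biphasic phosphate is mild enough for the pyranone and the TIPS ether.

Step 10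
Reactants: 19 6-[4,6-bis(methoxymethoxy)-2-methyl-3-{1-[4-(triisopropylsilyloxy)phenyl]vinyl}phenyl]-4-methoxy-2H-pyran-2-one
Product: 21 6-[4,6-dihydroxy-2-methyl-3-{1-[4-(triisopropylsilyloxy)phenyl]vinyl}phenyl]-4-methoxy-2H-pyran-2-one, via bis(trimethylsilyl) ether 20 (not isolated)
Conditions: TMSOTf, 2,2'-bipyridyl, MeCN, 0 °C to rt; then H2O
Reagents that add atoms: none
Why: Silyl triflate–bipyridyl cleavage of aryl MOM ethers transfers the methoxymethyl unit to bipyridyl as a pyridinium salt and leaves aryl trimethylsilyl ethers that hydrolyse on adding water, so neither free Brønsted acid nor a methoxymethyl cation should reach the electron-rich alkene and the TIPS ether stays.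

Step 11
Reactants: 21 6-[4,6-dihydroxy-2-methyl-3-{1-[4-(triisopropylsilyloxy)phenyl]vinyl}phenyl]-4-methoxy-2H-pyran-2-one, 22 carbon monoxide
Product: 23 (R)-6-{7-hydroxy-5-methyl-2-oxo-4-[4-(triisopropylsilyloxy)phenyl]chroman-6-yl}-4-methoxy-2H-pyran-2-one
Conditions: Pd2(dba)3 (2 mol%), (2S,2'S,3S,3'S)-WingPhos (4.8 mol%), TsOH·H2O (10 mol%), CO (10 bar), PhMe, 50 °C
Reagents that add atoms: none
Why: Zerovalent palladium and TsOH give a cationic hydride [(P–P)PdH]+ that inserts the alkene with H on C4 and Pd on the terminal C3 (the reverse sense would need a quaternary dibenzylic Pd–C bond), CO inserts into C3–Pd to make C2–C3, and the C8a hydroxyl displaces palladium from the acyl complex to form O1–C2, returning zerovalent palladium for reprotonation. The closest known reaction type is the palladium-catalysed asymmetric hydroesterification of 1,1-diarylethenes, which ends in lactonization to 4-aryl-3,4-dihydrocoumarins when one aryl ring carries an ortho hydroxyl. The lactone ring closes by 6-exo-trig acyl substitution at the acyl-palladium carbon, equivalent to C–O reductive elimination from an acyl(aryloxido) chelate. C4 is set in the hydride insertion under control of the P-stereogenic bisphosphine, whose pocket has to tell the twisted central ring (C5 methyl and C8a hydroxyl out of the alkene plane) from the coplanar 4-silyloxyphenyl ring. The step needs anti-Markovnikov regioselectivity, secured by the 1,1-disubstitution, and O1 over C7–OH chemoselectivity, secured because the C7 hydroxyl is para to C4a and cannot reach the acyl carbon while the TIPS ether masks the third phenol. Acid loading and temperature are kept low so that protonation of the electron-rich alkene should not lead to oligomers, and the acid-stable bisphosphine is preferred to ligands with P–N bonds.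

Step 12
Reactants: 23 (R)-6-{7-hydroxy-5-methyl-2-oxo-4-[4-(triisopropylsilyloxy)phenyl]chroman-6-yl}-4-methoxy-2H-pyran-2-one
Product: 24 (R)-6-[7-hydroxy-4-(4-hydroxyphenyl)-5-methyl-2-oxochroman-6-yl]-4-methoxy-2H-pyran-2-one (target)
Conditions: HF·pyridine, pyridine, THF, 0 °C to rt
Reagents that add atoms: none
Why: Fluoride-driven cleavage of the aryl silyl ether (Si–F bond formation) in a buffered, weakly acidic medium should neither open the aryl lactone nor affect C4, which is not enolisable.

**Compound list**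

1 | orcinol (5-methylbenzene-1,3-diol) | Cc1cc(O)cc(O)c1 | starting material
2 | 1,3-bis(methoxymethoxy)-5-methylbenzene | COCOc1cc(C)cc(OCOC)c1 | intermediate
3 | 2,4-dibromo-1,5-bis(methoxymethoxy)-3-methylbenzene | COCOc1cc(OCOC)c(Br)c(C)c1Br | intermediate
4 | carbon dioxide | O=C=O | starting material
5 | [3-bromo-4,6-bis(methoxymethoxy)-2-methylphenyl]lithium (aryllithium) | COCOc1cc(OCOC)c(Br)c(C)c1[Li] | intermediate
6 | 3-bromo-4,6-bis(methoxymethoxy)-2-methylbenzoic acid | COCOc1cc(OCOC)c(Br)c(C)c1C(=O)O | intermediate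
7 | 2,2,6-trimethyl-4H-1,3-dioxin-4-one | CC1=CC(=O)OC(C)(C)O1 | starting material
8 | [3-bromo-4,6-bis(methoxymethoxy)-2-methylphenyl](1H-imidazol-1-yl)methanone (acyl imidazole) | COCOc1cc(OCOC)c(Br)c(C)c1C(=O)n1ccnc1 | intermediate
9 | lithium 2,2-dimethyl-6-methylidene-6H-1,3-dioxin-4-olate (lithium dienolate) | C=C1C=C(O[Li])OC(C)(C)O1 | intermediate
10 | 6-{2-[3-bromo-4,6-bis(methoxymethoxy)-2-methylphenyl]-2-oxoethyl}-2,2-dimethyl-4H-1,3-dioxin-4-one | COCOc1cc(OCOC)c(Br)c(C)c1C(=O)CC1=CC(=O)OC(C)(C)O1 | intermediate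
11 | 5-[3-bromo-4,6-bis(methoxymethoxy)-2-methylphenyl]penta-1-ene-1,3,5-trione (acylketene) | COCOc1cc(OCOC)c(Br)c(C)c1C(=O)CC(=O)C=C=O | intermediate
12 | 6-[3-bromo-4,6-bis(methoxymethoxy)-2-methylphenyl]-4-hydroxy-2H-pyran-2-one (hydroxypyranone) | COCOc1cc(OCOC)c(Br)c(C)c1-c1cc(O)cc(=O)o1 | intermediate
13 | 6-[3-bromo-4,6-bis(methoxymethoxy)-2-methylphenyl]-4-methoxy-2H-pyran-2-one | COCOc1cc(OCOC)c(Br)c(C)c1-c1cc(OC)cc(=O)o1 | intermediate
14 | 4'-hydroxyacetophenone | CC(=O)c1ccc(O)cc1 | starting material
15 | 1-[4-(triisopropylsilyloxy)phenyl]ethanone | CC(=O)c1ccc(O[Si](C(C)C)(C(C)C)C(C)C)cc1 | intermediate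
16 | (E)-2,4,6-triisopropyl-N'-{1-[4-(triisopropylsilyloxy)phenyl]ethylidene}benzenesulfonohydrazide | C/C(=N\NS(=O)(=O)c1c(C(C)C)cc(C(C)C)cc1C(C)C)c1ccc(O[Si](C(C)C)(C(C)C)C(C)C)cc1 | intermediate
17 | {1-[4-(triisopropylsilyloxy)phenyl]vinyl}lithium (vinyllithium) | C=C([Li])c1ccc(O[Si](C(C)C)(C(C)C)C(C)C)cc1 | intermediate
18 | triisopropyl{4-[1-(4,4,5,5-tetramethyl-1,3,2-dioxaborolan-2-yl)vinyl]phenoxy}silane | C=C(B1OC(C)(C)C(C)(C)O1)c1ccc(O[Si](C(C)C)(C(C)C)C(C)C)cc1 | intermediate
19 | 6-[4,6-bis(methoxymethoxy)-2-methyl-3-{1-[4-(triisopropylsilyloxy)phenyl]vinyl}phenyl]-4-methoxy-2H-pyran-2-one | COc1cc(-c2c(C)c(C(=C)c3ccc(O[Si](C(C)C)(C(C)C)C(C)C)cc3)c(OCOC)cc2OCOC)oc(=O)c1 | intermediate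
20 | 4-methoxy-6-[2-methyl-3-{1-[4-(triisopropylsilyloxy)phenyl]vinyl}-4,6-bis(trimethylsilyloxy)phenyl]-2H-pyran-2-one (bis(trimethylsilyl) ether) | COc1cc(-c2c(C)c(C(=C)c3ccc(O[Si](C(C)C)(C(C)C)C(C)C)cc3)c(O[Si](C)(C)C)cc2O[Si](C)(C)C)oc(=O)c1 | intermediate
21 | 6-[4,6-dihydroxy-2-methyl-3-{1-[4-(triisopropylsilyloxy)phenyl]vinyl}phenyl]-4-methoxy-2H-pyran-2-one (key-step precursor) | COc1cc(-c2c(O)cc(O)c(c2C)C(=C)c2ccc(O[Si](C(C)C)(C(C)C)C(C)C)cc2)oc(=O)c1 | intermediate
22 | carbon monoxide | [C-]#[O+] | starting material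
23 | (R)-6-{7-hydroxy-5-methyl-2-oxo-4-[4-(triisopropylsilyloxy)phenyl]chroman-6-yl}-4-methoxy-2H-pyran-2-one (key-step product, 4R) | COc1cc(-c2c(O)cc3c(c2C)[C@@H](c2ccc(O[Si](C(C)C)(C(C)C)C(C)C)cc2)CC(=O)O3)oc(=O)c1 | intermediate
24 | (R)-6-[7-hydroxy-4-(4-hydroxyphenyl)-5-methyl-2-oxochroman-6-yl]-4-methoxy-2H-pyran-2-one | COc1cc(-c2c(O)cc3c(c2C)[C@@H](c2ccc(O)cc2)CC(=O)O3)oc(=O)c1 | target

**Count**

Total step count: 12. Longest linear sequence: 9 steps (steps 1–5 and 9–12, from orcinol); the boronate branch (steps 6–8) joins at step 9.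

**Steps most likely to fail**

1. Step 11. The process at risk is weak enantioface discrimination in the hydride insertion, or its erosion by reversible β-hydride elimination before CO insertion. The fallback sets out from 21 and gives up asymmetric induction. Carbonylative lactonization with an achiral catalyst (Pd(OAc)2, Xantphos, TsOH·H2O, CO, PhMe, 60 °C) should give racemic 6-{7-hydroxy-5-methyl-2-oxo-4-[4-(triisopropylsilyloxy)phenyl]chroman-6-yl}-4-methoxy-2H-pyran-2-one F1. F1 is resolved by preparative chromatography on a chiral stationary phase (cellulose tris(3,5-dimethylphenylcarbamate)). The (R)-enantiomer is 23, where the route is rejoined; the (S)-enantiomer, (S)-6-{7-hydroxy-5-methyl-2-oxo-4-[4-(triisopropylsilyloxy)phenyl]chroman-6-yl}-4-methoxy-2H-pyran-2-one F2, is set aside.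

2. Step 9. The process at risk is slow oxidative addition and transmetalation at the doubly ortho-substituted C–Br bond, which leaves time for protodeboronation of 18. The fallback sets out from 13 and 15 and needs no boron reagent. Ketone 15 is condensed with TsNHNH2 (MeOH, rt) to (E)-4-methyl-N'-{1-[4-(triisopropylsilyloxy)phenyl]ethylidene}benzenesulfonohydrazide F3. F3 is joined to 13 in a Barluenga coupling (Pd2(dba)3, XPhos, LiOt-Bu, dioxane, 90 °C): the diazo compound formed in situ inserts as a carbene into the Ar–Pd bond, and β-hydride elimination from the methyl group should give the 1,1-diarylethene. The route is rejoined at 19.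

3. Step 10. The process at risk is attack of the released methoxymethyl electrophile or of adventitious acid on the electron-rich alkene, or incomplete acetal cleavage. The fallback sets out from 13 and changes the order of events. The MOM groups are removed before the alkene exists (HCl, MeOH, 50 °C) to give 6-(3-bromo-4,6-dihydroxy-2-methylphenyl)-4-methoxy-2H-pyran-2-one F4. The free bromoresorcinol F4 is then coupled with 18 (Pd(OAc)2, SPhos, excess K3PO4, dioxane/H2O, 90 °C), which should give the precursor directly. The route is rejoined at 21.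

Further compounds
F1 | step 11 | racemic 6-{7-hydroxy-5-methyl-2-oxo-4-[4-(triisopropylsilyloxy)phenyl]chroman-6-yl}-4-methoxy-2H-pyran-2-one | COc1cc(-c2c(O)cc3c(c2C)C(c2ccc(O[Si](C(C)C)(C(C)C)C(C)C)cc2)CC(=O)O3)oc(=O)c1
F2 | step 11 | (S)-6-{7-hydroxy-5-methyl-2-oxo-4-[4-(triisopropylsilyloxy)phenyl]chroman-6-yl}-4-methoxy-2H-pyran-2-one | COc1cc(-c2c(O)cc3c(c2C)[C@H](c2ccc(O[Si](C(C)C)(C(C)C)C(C)C)cc2)CC(=O)O3)oc(=O)c1
F3 | step 9 | (E)-4-methyl-N'-{1-[4-(triisopropylsilyloxy)phenyl]ethylidene}benzenesulfonohydrazide | C/C(=N\NS(=O)(=O)c1ccc(C)cc1)c1ccc(O[Si](C(C)C)(C(C)C)C(C)C)cc1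
F4 | step 10 | 6-(3-bromo-4,6-dihydroxy-2-methylphenyl)-4-methoxy-2H-pyran-2-one | COc1cc(-c2c(C)c(Br)c(O)cc2O)oc(=O)c1
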